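The target and the cross product compete for one starting material, and if each route is first order in it, its charge drops out of their ratio. So you can test that on the readings before trusting any fit.

| setting | west | north-west | south | south-east | midnight | spring | noon |
|---|---|---|---|---|---|---|---|
| starting material | 0.050 M | 0.050 M | 0.050 M | 0.025 M | 0.050 M | 0.050 M (fed, over 3.0 h) | 0.050 M |
| partner | 0.075 M | 0.075 M | 0.075 M | 0.075 M | 0.0750 M (fed, over 3.0 h) | 0.0750 M | 0.0750 M |
| second substrate | 0.050 M | 0.025 M | 0.038 M | 0.050 M | 0.0500 M | 0.0500 M | 0.0500 M |
| protic impurity | 0.010 M | 0.010 M | 0.010 M | 0.010 M | 0.0100 M | 0.0100 M | 0.0100 M |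
| remark | run made earlier | run made earlier | run made earlier | run made earlier | all else is in the flask from the start; the feed brings no volume worth counting | all else is in the flask from the start; the feed brings no volume worth counting | everything together at the start |
| time |  |  |  |  | 5.0 h | 5.0 h | 5.0 h |

- west (time / h: target / %, cross product / %): 0.200: 4.1, 3.1; 0.667: 5.7, 8.8; 1.00: 5.3, 10.8; 1.50: 6.2, 14.4; 2.50: 6.1, 19.1; 3.00: 6.7, 20.8
- north-west (time / h: target / %, cross product / %): 0.417: 5.3, 2.6; 0.667: 5.8, 4.3; 1.00: 6.2, 5.8; 2.00: 6.7, 8.6; 3.00: 7.4, 11.2; 5.00: 8.2, 13.2
- south (time / h: target / %, cross product / %): 0.333: 4.9, 3.3; 1.00: 5.7, 8.5; 2.00: 6.2, 13.8; 2.50: 6.5, 14.9; 4.00: 7.1, 18.2; 5.00: 7.7, 19.2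
- south-east (time / h: target / %, cross product / %): 0.417: 4.9, 6.2; 0.833: 5.8, 10.1; 1.33: 5.6, 14.3; 2.50: 6.4, 19.7; 5.00: 7.9, 25.6

(scatter of a reading: 0.3 percentage points)

- the earlier runs were read with a standard deviation of 0.3 percentage points
- steps that have been proposed: starting material + partner -> target; second substrate + partner -> second product; starting material + second substrate -> cross product; partner + protic impurity -> quenched reagent; target <-> isomer of the product

* the best flask by share of target in target plus cross product; "all alike" if 1.5 percentage points covers them all (midnight / spring / noon / all alike)
* share of target in target plus cross product at the end, midnight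
* share of target in target plus cross product at the end, spring
* share of target in target plus cross product at the end, noon

Take usable partner as partner charged less protic impurity charged. At 5.0 h, divide target over cross product by usable partner per second substrate, and call the mean the 0.237 branch constant, an apparent selectivity factor. The north-west, south and south-east runs give 0.239, 0.234 and 0.237.

Now take two extremes. With usable partner present from the start, the ratio is 0.308, so the share is 23.5%. With no partner in the flask, the proposed step to target stops and the share is nil. My reckoning puts noon at the first extreme. I give spring the same figure as a first guess, but its feed may change how partner runs down, and this reckoning does not follow that, so it does not part spring from noon.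

Midnight lies between. As a crude assumption for midnight, let the impurity take the first of the feed and let nothing else consume partner: the feed then covers the impurity in 0.400 h, and usable partner climbs, averaging 0.0429 M over the run. That gives me 16.9%, lower than the first extreme.

The forecast chose spring: midnight 11.5% (8% to 16%), spring 25% (21% to 30%), noon 24% (22% to 26%), adding “Spring and noon are nearly tied”. My midnight figure stands above its range.

    starting material + partner → target (k = 4.49 M⁻¹ h⁻¹)
    second substrate + partner → second product (k = 3.06 M⁻¹ h⁻¹)
    starting material + second substrate → cross product (k = 3.20 M⁻¹ h⁻¹)
    partner + protic impurity → quenched reagent (k = 22.2 M⁻¹ h⁻¹)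
    target ⇌ isomer of the product (K = 6.26, k = 4.66 h⁻¹)

The flasks give midnight 14.7%, spring 23.6% and noon 21.6%, so spring leads and the forecast stands. Spring's share has moved 5 points at 0.0625 M of partner, which would leave the forecast's range. Spring's own branch constant comes to 0.238. Carry the mean constant to the spring flask with 0.13 M of partner: the ratio is 0.569 and the share 36.3%. That flask gives 45.4%, with 21.3% of its second substrate left at 5.00 h.

The earlier runs and the new flask are simulated for substances that don't exist; noise was put on by code.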